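**Strategy**

Ring B is built, not substituted. Its C3–C4–C5–C6 segment (prenyl-bearing C3, C4–OH, C5–H, C6–OH) is the diene part of a 1-methoxy-1,3-bis(trimethylsilyloxy)diene made from sulcatone, and C1–C2 is the triple bond of a tert-butoxy ynone that already carries ring A. One Diels–Alder reaction with aromatisation forms C2–C3 and C1–C6, closes ring B and sets the whole benzophenone. The feature exploited is the oxygenation of ring B: O at C2, C4 and C6, each ortho or para to the C1 acyl group, which matches the polarity of an electron-rich diene and a push–pull alkyne; the C3 prenyl arrives within the diene. Acid finally frees the C2 and ring-A hydroxyls.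

Key step: step 9

Remark on the chemistry: tert-butoxyacetylene is volatile, thermally fragile and not assumed to be a stock chemical. Its lithium salt is therefore generated in the flask from (E)-1-tert-butoxy-1,2-dichloroethene, made from trichloroethylene and KOt-Bu. The target is achiral; the transient sp3 centres in 20 and 22 are racemic or unassigned and disappear.

**Route**

Step 1
Reactants: 1 sulcatone (6-methylhept-5-en-2-one)
Product: 2 methyl 7-methyl-3-oxooct-6-enoate
Conditions: NaH, (MeO)2CO, THF, reflux; then aq HCl, 0 °C
Reagents that add atoms: dimethyl carbonate, COC(=O)OC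
Why: Crossed Claisen-type C-methoxycarbonylation, in which the methyl-side enolate of the methyl ketone is acylated by the carbonate and deprotonation of the β-keto ester drives the reaction to the linear product.

Step 2
Reactants: 2 methyl 7-methyl-3-oxooct-6-enoate
Product: 3 methyl (2E)-7-methyl-3-(trimethylsilyloxy)octa-2,6-dienoate
Conditions: TMSCl, Et3N, toluene, 20 °C
Reagents that add atoms: chlorotrimethylsilane, C[Si](C)(C)Cl
Why: Soft enolisation and O-silylation of a β-keto ester gives the silyl enol ether, expected mainly as the 2E isomer, whose geometry is irrelevant because this double bond is relocated in step 3.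

Step 3
Reactants: 3 methyl (2E)-7-methyl-3-(trimethylsilyloxy)octa-2,6-dienoate
Product: 5 (1Z,3Z)-1-methoxy-7-methyl-1,3-bis(trimethylsilyloxy)octa-1,3,6-triene, via lithium dienolate 4 (not isolated)
Conditions: LDA, THF, −78 °C; then TMSCl, −78 → 20 °C
Reagents that add atoms: chlorotrimethylsilane, C[Si](C)(C)Cl
Why: γ-Deprotonation of the silyloxy enoate and O-silylation of the ester dienolate is the standard preparation of 1-alkoxy-1,3-bis(silyloxy)-1,3-dienes, and the 3Z geometry places the prenyl chain on the outside of the s-cis diene.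

Step 4
Reactants: 6 3-hydroxybenzoic acid
Product: 8 3-(methoxymethoxy)benzoic acid, via methoxymethyl ester 7 (not isolated)
Conditions: MOMCl, i-Pr2NEt, CH2Cl2, 0 → 20 °C; then NaOH, MeOH–H2O, 20 °C; aq HCl to pH 3–4, 0 °C
Reagents that add atoms: chloromethyl methyl ether, COCCl
Why: O-Alkylation of both acidic hydroxyls with MOMCl followed by saponification of the labile MOM ester leaves the base-stable aryl MOM ether (Williamson-type etherification, ester hydrolysis).

Step 5
Reactants: 8 3-(methoxymethoxy)benzoic acid; 9 prenyl bromide (1-bromo-3-methylbut-2-ene)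
Product: 12 3-(methoxymethoxy)-2-(3-methylbut-2-enyl)benzoic acid, via dilithiated benzoate 10 (not isolated), via arylcopper carboxylate 11 (not isolated)
Conditions: LiTMP (2.5 equiv), THF, 0 °C; CuBr·SMe2, −40 °C; then 9, −40 → 20 °C; aq HCl to pH 3–4, 0 °C
Reagents that add atoms: none
Why: Directed ortho-metalation of the unprotected benzoate removes C2–H, the only hydrogen flanked by both the carboxylate and the OMOM group, and the arylcopper formed by lithium-to-copper exchange is alkylated by prenyl bromide at its primary carbon, which keeps the prenyl group linear.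

Step 6
Reactants: 12 3-(methoxymethoxy)-2-(3-methylbut-2-enyl)benzoic acid
Product: 14 N-methoxy-N-methyl-3-(methoxymethoxy)-2-(3-methylbut-2-enyl)benzamide, via acylimidazole 13 (not isolated)
Conditions: CDI, CH2Cl2, 20 °C; then MeNH(OMe)·HCl, 20 °C
Reagents that add atoms: N,O-dimethylhydroxylamine hydrochloride, CNOC.Cl
Why: Activation as the acylimidazole and aminolysis is a Weinreb amide synthesis that generates no strong acid, so the MOM ether and the prenyl alkene are spared.

Step 7
Reactants: 15 trichloroethylene; 16 potassium tert-butoxide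
Product: 17 (E)-1-tert-butoxy-1,2-dichloroethene
Conditions: t-BuOH (cat.), THF, −50 → 20 °C
Reagents that add atoms: none
Why: Known 1,2-dichlorovinyl ether synthesis, in which the alkoxide eliminates HCl from trichloroethylene to dichloroacetylene (never isolated), adds to it, and the vinyl anion is protonated by tert-butanol in an overall anti addition.

Step 8
Reactants: 17 (E)-1-tert-butoxy-1,2-dichloroethene; 14 N-methoxy-N-methyl-3-(methoxymethoxy)-2-(3-methylbut-2-enyl)benzamide
Product: 21 3-tert-butoxy-1-[3-(methoxymethoxy)-2-(3-methylbut-2-enyl)phenyl]prop-2-yn-1-one, via tert-butoxy(chloro)acetylene 18 (not isolated), via lithium tert-butoxyacetylide 19 (not isolated), via tetrahedral lithium adduct 20 (not isolated)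
Conditions: 17, n-BuLi (2 equiv per 17), THF, −78 °C; then 14, −78 → −40 °C; AcOH, −78 °C
Reagents that add atoms: none
Why: Dehydrochlorination and chlorine–lithium exchange give the alkoxyacetylide, and its addition to the amide is a Weinreb ketone synthesis in which chelated adduct 20 prevents over-addition and the cold acidic quench protonates the released amine before it can add to the ynone.

Step 9
Reactants: 5 (1Z,3Z)-1-methoxy-7-methyl-1,3-bis(trimethylsilyloxy)octa-1,3,6-triene; 21 3-tert-butoxy-1-[3-(methoxymethoxy)-2-(3-methylbut-2-enyl)phenyl]prop-2-yn-1-one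
Product: 24 [2-tert-butoxy-4,6-dihydroxy-3-(3-methylbut-2-enyl)phenyl][3-(methoxymethoxy)-2-(3-methylbut-2-enyl)phenyl]methanone, via cycloadduct 22 (not isolated), via bis(trimethylsilyl) ether 23 (not isolated)
Conditions: 5 (2.5 equiv), toluene (1 M), −20 → 20 °C, dark; then aq citric acid, THF, 0 °C
Reagents that add atoms: none
Why: Proposed new method: diene 5 and push–pull ynone 21 are polarity-matched, so the prenyl-bearing diene terminus (largest HOMO coefficient) should bond to the alkyne carbon β to the ketone, which carries O-t-Bu and is the acceptor site of this vinylogous ester, while the ketene-acetal carbon bonds to the α carbon, in an asynchronous [4+2] cycloaddition or, at the stepwise limit, by Mukaiyama–Michael addition followed by closure of the allenolate carbon onto the oxocarbenium carbon. The closest known reaction type is the Diels–Alder reaction of 1-alkoxy-1,3-bis(silyloxy)dienes with acetylenic ketones and esters, which gives resorcinols after loss of the alcohol; an alkoxy group on the alkyne is the untested element. Ring B, the only ring formed, closes in the [4+2] mode (6-exo-trig in the stepwise variant); cycloadduct 22 then aromatises by 1,4-elimination of methanol across C3–H/C6–OMe to 23, whose aryl silyl ethers are hydrolysed in the mild acidic work-up. No stereocentre is created in the product: the two sp3 carbons of 22 form without control and both become aromatic. The step needs regioselectivity (O-t-Bu at C2 next to the prenyl at C3, OH at C4 and C6), secured by the matching donor/acceptor polarisation of both partners, and chemoselectivity against closure through the central diene carbon onto the ketone, favoured by omitting any Lewis acid. It is run at or below 20 °C because tert-butyl ynol ethers lose isobutene to ketenes on warming, and the MOM ether and both prenyl alkenes are inert under these neutral conditions.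

Step 10
Reactants: 24 [2-tert-butoxy-4,6-dihydroxy-3-(3-methylbut-2-enyl)phenyl][3-(methoxymethoxy)-2-(3-methylbut-2-enyl)phenyl]methanone
Product: 26 cudraphenone D, via ring-A MOM ether 25 (not isolated)
Conditions: HCl (0.5 M in MeOH), 0 → 25 °C
Reagents that add atoms: none
Why: Acid-catalysed solvolysis, in which the congested aryl tert-butyl ether next to the ketone ionises first (isobutene lost, cation otherwise trapped by methanol and not by C5) and the MOM acetal is then transacetalised by methanol, conditions of a kind commonly tolerated by ortho-prenyl phenols.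

**Compound list**

1 | sulcatone (6-methylhept-5-en-2-one) | CC(=O)CCC=C(C)C | starting material
2 | methyl 7-methyl-3-oxooct-6-enoate | COC(=O)CC(=O)CCC=C(C)C | intermediate
3 | methyl (2E)-7-methyl-3-(trimethylsilyloxy)octa-2,6-dienoate | COC(=O)/C=C(/O[Si](C)(C)C)CCC=C(C)C | intermediate
4 | lithium (1E,3Z)-1-methoxy-7-methyl-3-(trimethylsilyloxy)octa-1,3,6-trien-1-olate | CO/C([O-])=C/C(O[Si](C)(C)C)=C/CC=C(C)C.[Li+] | intermediate (not isolated)
5 | (1Z,3Z)-1-methoxy-7-methyl-1,3-bis(trimethylsilyloxy)octa-1,3,6-triene | CO/C(O[Si](C)(C)C)=C/C(O[Si](C)(C)C)=C/CC=C(C)C | intermediate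
6 | 3-hydroxybenzoic acid | OC(=O)c1cccc(O)c1 | starting material
7 | methoxymethyl 3-(methoxymethoxy)benzoate | COCOC(=O)c1cccc(OCOC)c1 | intermediate (not isolated)
8 | 3-(methoxymethoxy)benzoic acid | COCOc1cccc(C(=O)O)c1 | intermediate
9 | prenyl bromide (1-bromo-3-methylbut-2-ene) | CC(C)=CCBr | starting material
10 | lithium 2-lithio-3-(methoxymethoxy)benzoate | COCOc1cccc(C(=O)[O-])c1[Li].[Li+] | intermediate (not isolated)
11 | lithium 2-cuprio-3-(methoxymethoxy)benzoate | COCOc1cccc(C(=O)[O-])c1[Cu].[Li+] | intermediate (not isolated)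
12 | 3-(methoxymethoxy)-2-(3-methylbut-2-enyl)benzoic acid | CC(C)=CCc1c(OCOC)cccc1C(=O)O | intermediate
13 | 1-[3-(methoxymethoxy)-2-(3-methylbut-2-enyl)benzoyl]imidazole | CC(C)=CCc1c(OCOC)cccc1C(=O)n1ccnc1 | intermediate (not isolated)
14 | N-methoxy-N-methyl-3-(methoxymethoxy)-2-(3-methylbut-2-enyl)benzamide | CC(C)=CCc1c(OCOC)cccc1C(=O)N(C)OC | intermediate
15 | trichloroethylene | ClC=C(Cl)Cl | starting material
16 | potassium tert-butoxide | CC(C)(C)[O-].[K+] | starting material
17 | (E)-1-tert-butoxy-1,2-dichloroethene | Cl/C=C(/Cl)OC(C)(C)C | intermediate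
18 | 1-tert-butoxy-2-chloroethyne | CC(C)(C)OC#CCl | intermediate (not isolated)
19 | lithium tert-butoxyacetylide | CC(C)(C)OC#C[Li] | intermediate (not isolated)
20 | lithium 3-tert-butoxy-1-[methoxy(methyl)amino]-1-[3-(methoxymethoxy)-2-(3-methylbut-2-enyl)phenyl]prop-2-yn-1-olate (racemic) | CC(C)=CCc1c(OCOC)cccc1C([O-])(C#COC(C)(C)C)N(C)OC.[Li+] | intermediate (not isolated)
21 | 3-tert-butoxy-1-[3-(methoxymethoxy)-2-(3-methylbut-2-enyl)phenyl]prop-2-yn-1-one | CC(C)=CCc1c(OCOC)cccc1C(=O)C#COC(C)(C)C | intermediate
22 | [2-tert-butoxy-6-methoxy-3-(3-methylbut-2-enyl)-4,6-bis(trimethylsilyloxy)cyclohexa-1,4-dien-1-yl][3-(methoxymethoxy)-2-(3-methylbut-2-enyl)phenyl]methanone (configuration at C3 and C6 unassigned) | CC(C)=CCc1c(OCOC)cccc1C(=O)C1=C(OC(C)(C)C)C(CC=C(C)C)C(O[Si](C)(C)C)=CC1(OC)O[Si](C)(C)C | intermediate (not isolated)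
23 | [2-tert-butoxy-3-(3-methylbut-2-enyl)-4,6-bis(trimethylsilyloxy)phenyl][3-(methoxymethoxy)-2-(3-methylbut-2-enyl)phenyl]methanone | CC(C)=CCc1c(OCOC)cccc1C(=O)c1c(O[Si](C)(C)C)cc(O[Si](C)(C)C)c(CC=C(C)C)c1OC(C)(C)C | intermediate (not isolated)
24 | [2-tert-butoxy-4,6-dihydroxy-3-(3-methylbut-2-enyl)phenyl][3-(methoxymethoxy)-2-(3-methylbut-2-enyl)phenyl]methanone | CC(C)=CCc1c(OCOC)cccc1C(=O)c1c(O)cc(O)c(CC=C(C)C)c1OC(C)(C)C | intermediate
25 | [3-(methoxymethoxy)-2-(3-methylbut-2-enyl)phenyl][2,4,6-trihydroxy-3-(3-methylbut-2-enyl)phenyl]methanone | CC(C)=CCc1c(OCOC)cccc1C(=O)c1c(O)cc(O)c(CC=C(C)C)c1O | intermediate (not isolated)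
26 | cudraphenone D, [3-hydroxy-2-(3-methylbut-2-enyl)phenyl][2,4,6-trihydroxy-3-(3-methylbut-2-enyl)phenyl]methanone (achiral) | CC(C)=CCc1c(O)cccc1C(=O)c1c(O)cc(O)c(CC=C(C)C)c1O | target

**Step count and risk**

Total steps: 10. Longest linear sequence: 6 steps (4, 5, 6, 8, 9, 10, from 3-hydroxybenzoic acid).

Steps most likely to fail:

1. Step 9 (key step). The alkoxy donor may slow the cycloaddition below the rate at which the ynol ether loses isobutene. The first Michael adduct may also close through the central diene carbon onto the ketone, or be hydrolysed open-chain during work-up. The fallback uses known chemistry, a convergent aryllithium acylation; it sets out from Weinreb amide 14 and prenyl bromide 9 and comes back to the route at target 26. Phloroglucinol F1 is converted with MOMCl and i-Pr2NEt into 1,3,5-tris(methoxymethoxy)benzene F2. Ortho-lithiation (n-BuLi, THF, 0 °C), transfer to copper with CuBr·SMe2 and alkylation with 9 should give 1,3,5-tris(methoxymethoxy)-2-(3-methylbut-2-enyl)benzene F3. A second ortho-lithiation between two OMOM groups (n-BuLi, TMEDA, THF, 0 °C) and acylation by 14 in the same flask should give [3-(methoxymethoxy)-2-(3-methylbut-2-enyl)phenyl][2,4,6-tris(methoxymethoxy)-3-(3-methylbut-2-enyl)phenyl]methanone F4. HCl in MeOH then removes the four MOM groups to give 26.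

2. Step 5. Metalation of the dianion may occur at C4 or C6 instead of C2, or remain incomplete under the amide-base equilibrium, and the base may attack the carboxylate. The fallback replaces the carboxylate by a stronger directing group and reaches the ynone through an aldehyde; it sets out from acid 8 (with 9 and 17) and comes back at ynone 21. Acid 8 is converted (CDI, then Et2NH) into N,N-diethyl-3-(methoxymethoxy)benzamide F5. Its C2, flanked by the amide and the OMOM group, is lithiated with s-BuLi/TMEDA at −78 °C, and CuBr·SMe2 followed by 9 should give N,N-diethyl-3-(methoxymethoxy)-2-(3-methylbut-2-enyl)benzamide F6. Cp2Zr(H)Cl in THF reduces the tertiary amide to 3-(methoxymethoxy)-2-(3-methylbut-2-enyl)benzaldehyde F7. Addition of lithium tert-butoxyacetylide 19, made as in step 8, gives racemic 3-tert-butoxy-1-[3-(methoxymethoxy)-2-(3-methylbut-2-enyl)phenyl]prop-2-yn-1-ol F8, and MnO2 in CH2Cl2 at 0 °C oxidises it to 21.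

3. Step 10. Protic acid may cyclise a prenyl group onto its ortho phenol (chroman formation), add to the alkenes, or let the tert-butyl cation alkylate C5; one of the two ethers may also resist. The fallback transprotects instead of solvolysing; it sets out from 24 and comes back at 26. TMSOTf with 2,2′-bipyridyl in CH2Cl2 (0 → 20 °C) should exchange the aryl MOM ether and the tert-butyl ether for silyl ethers (isobutene being lost to the base) and silylate the free phenols, giving [3-(trimethylsilyloxy)-2-(3-methylbut-2-enyl)phenyl][2,4,6-tris(trimethylsilyloxy)-3-(3-methylbut-2-enyl)phenyl]methanone F9. K2CO3 in MeOH then removes the four silyl groups to give 26, so the prenylated phenols never meet protic acid.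

**Further compounds**

F1 | step 9 | phloroglucinol (benzene-1,3,5-triol) | Oc1cc(O)cc(O)c1
F2 | step 9 | 1,3,5-tris(methoxymethoxy)benzene | COCOc1cc(OCOC)cc(OCOC)c1
F3 | step 9 | 1,3,5-tris(methoxymethoxy)-2-(3-methylbut-2-enyl)benzene | CC(C)=CCc1c(OCOC)cc(OCOC)cc1OCOC
F4 | step 9 | [3-(methoxymethoxy)-2-(3-methylbut-2-enyl)phenyl][2,4,6-tris(methoxymethoxy)-3-(3-methylbut-2-enyl)phenyl]methanone | CC(C)=CCc1c(OCOC)cccc1C(=O)c1c(OCOC)cc(OCOC)c(CC=C(C)C)c1OCOC
F5 | step 5 | N,N-diethyl-3-(methoxymethoxy)benzamide | CCN(CC)C(=O)c1cccc(OCOC)c1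
F6 | step 5 | N,N-diethyl-3-(methoxymethoxy)-2-(3-methylbut-2-enyl)benzamide | CCN(CC)C(=O)c1cccc(OCOC)c1CC=C(C)C
F7 | step 5 | 3-(methoxymethoxy)-2-(3-methylbut-2-enyl)benzaldehyde | CC(C)=CCc1c(OCOC)cccc1C=O
F8 | step 5 | 3-tert-butoxy-1-[3-(methoxymethoxy)-2-(3-methylbut-2-enyl)phenyl]prop-2-yn-1-ol (racemic) | CC(C)=CCc1c(OCOC)cccc1C(O)C#COC(C)(C)C
F9 | step 10 | [3-(trimethylsilyloxy)-2-(3-methylbut-2-enyl)phenyl][2,4,6-tris(trimethylsilyloxy)-3-(3-methylbut-2-enyl)phenyl]methanone | CC(C)=CCc1c(O[Si](C)(C)C)cccc1C(=O)c1c(O[Si](C)(C)C)cc(O[Si](C)(C)C)c(CC=C(C)C)c1O[Si](C)(C)C
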